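Rings are lettered A–F from the 2,4,6-trihydroxyphenoxy end. Ring D runs C-1 (O to C), C-2 (H), C-3 (OH), C-4 (O to E), C-5 (OH), C-6 (H). Ring D is not coupled to its neighbours but grown last between them. The feature exploited is the meta-related C-1 ether and C-3 hydroxyl around C-2–H, the pattern left when an aryloxyalkyne is fused to a ketene carbonyl. One photo-Wolff/[2+2]/4π/6π cascade merges an A–B–C ethynyl ether with the vinylketene from a (Z)-3-methoxy-4-(E–F-oxy) diazobutenone, making C-2–C-3, C-3–C-4, C-5–C-6 and C-6–C-1. The congested C-1–O and C-4–O bonds thus exist beforehand, made on alkyne and alkene carbons.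

Key step: step 14

Remark: the target has no stereocentre and no rotationally locked axis, so it is achiral; the only stereochemical element to control is the C=C geometry of 26–33.

Step 1
Reactants: 1 2,4,6-trimethoxyphenol (ring A); 2 4-fluoro-2,6-dimethoxybenzaldehyde (ring B)
Product: 3 2,6-dimethoxy-4-(2,4,6-trimethoxyphenoxy)benzaldehyde (A–B aldehyde)
Conditions: K2CO3, DMF (degassed), 110 °C, Ar
Reagents that add atoms: none
Why: SNAr should proceed because the fluoride sits para to the formyl acceptor at an unhindered carbon with both methoxy groups meta to it, so the crowded but strongly nucleophilic phenoxide of 1 meets neither steric nor electronic opposition.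

Step 2
Reactants: 3 A–B aldehyde
Product: 5 2,6-dimethoxy-4-(2,4,6-trimethoxyphenoxy)phenol (A–B phenol), via aryl formate 4 (not isolated)
Conditions: mCPBA, CH2Cl2, 0 °C → rt; aq. Na2S2O3 wash; K2CO3 (cat.), MeOH, rt
Reagents that add atoms: mCPBA, OOC(=O)c1cccc(Cl)c1
Why: In this Baeyer–Villiger oxidation the aryl ring, with two ortho and one para oxygen donor, should be the only group to migrate, and the formate shields the oxidisable phenol until the peracid is washed out and catalytic methanolysis frees it.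

Step 3
Reactants: 6 5-fluoro-1,2,3-trimethoxybenzene (ring C)
Product: 8 6-fluoro-2,3,4-trimethoxybenzaldehyde, via aryllithium 7 (not isolated)
Conditions: n-BuLi, THF, −78 °C; DMF, −78 °C; aq. HCl
Reagents that add atoms: n-butyllithium, [Li]CCCC (Li of 7); N,N-dimethylformamide, CN(C)C=O (CHO of 8)
Why: Directed ortho-metalation removes the proton between F and OMe (the two free ring positions are equivalent), the aryllithium resists benzyne loss at −78 °C, and DMF formylates it.

Step 4
Reactants: 5 A–B phenol; 8 6-fluoro-2,3,4-trimethoxybenzaldehyde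
Product: 9 2,3,4-trimethoxy-6-[2,6-dimethoxy-4-(2,4,6-trimethoxyphenoxy)phenoxy]benzaldehyde (A–B–C aldehyde)
Conditions: Cs2CO3, DMSO (degassed), 120 °C, Ar
Reagents that add atoms: none
Why: This is an SNAr on an ortho-fluorobenzaldehyde in which the only methoxy group para to the reacting carbon is the middle one of three, twisted out of conjugation and therefore only weakly deactivating, while caesium phenoxide in DMSO supplies the nucleophilicity.

Step 5
Reactants: 9 A–B–C aldehyde
Product: 11 2,3,4-trimethoxy-6-[2,6-dimethoxy-4-(2,4,6-trimethoxyphenoxy)phenoxy]phenol (A–B–C phenol), via aryl formate 10 (not isolated)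
Conditions: mCPBA, CH2Cl2, 0 °C → rt; aq. Na2S2O3 wash; K2CO3 (cat.), MeOH, rt
Reagents that add atoms: mCPBA, OOC(=O)c1cccc(Cl)c1
Why: Baeyer–Villiger oxidation with aryl migration is favoured by the ortho methoxy, ortho aryloxy and para methoxy donors of ring C, and methanolysis of the formate places the hydroxyl on C-6 of ring C.

Step 6
Reactants: 11 A–B–C phenol; 12 trichloroethylene
Product: 14 (E)-1,2-dichlorovinyl ether of 11, via dichloroacetylene 13 (not isolated)
Conditions: K2CO3, DMF, 70 °C, N2
Reagents that add atoms: none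
Why: In this nucleophilic vinylation of a phenol with trichloroethylene the base generates dichloroacetylene, and the phenoxide adds to its slim sp carbon in anti fashion, which tolerates both ortho substituents and gives the E ether.

Step 7
Reactants: 14 (E)-1,2-dichlorovinyl ether
Product: 17 ethynyl ether of 11 (A–B–C ethynyl ether with ethynyloxy on C-6 of ring C), via chloroethynyl ether 15 (not isolated), via lithium acetylide 16 (not isolated)
Conditions: n-BuLi (3 equiv), Et2O–THF, −78 → −40 °C; H2O, −78 °C; quick filtration over basic alumina, used at once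
Reagents that add atoms: n-butyllithium, [Li]CCCC (Li of 16)
Why: The dichlorovinyl ether route to ynol ethers runs through β-elimination of HCl, Cl/Li exchange and protonation, and any stray ring lithiation is reversed by the same protic quench.

Step 8
Reactants: 18 2,6-dimethoxyphenol (ring E); 19 5-iodo-1,2,3-trimethoxybenzene (ring F)
Product: 20 5-(2,6-dimethoxyphenoxy)-1,2,3-trimethoxybenzene
Conditions: CuI (10 mol %), picolinic acid (20 mol %), K3PO4, DMSO, 90 °C
Reagents that add atoms: none
Why: Ullmann diaryl ether coupling under CuI/picolinic acid, conditions suited to 2,6-disubstituted phenols, joins an electron-rich phenol to an aryl iodide whose reacting carbon has no ortho substituent.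

Step 9
Reactants: 20 5-(2,6-dimethoxyphenoxy)-1,2,3-trimethoxybenzene
Product: 22 3,5-dimethoxy-4-(3,4,5-trimethoxyphenoxy)phenol (E–F phenol), via pinacol boronate 21 (not isolated)
Conditions: [Ir(OMe)(cod)]2 (1.5 mol %), dtbpy (3 mol %), B2pin2, THF, 80 °C; then 30 % H2O2, aq. NaOH, 0 °C → rt
Reagents that add atoms: bis(pinacolato)diboron, CC1(C)OB(OC1(C)C)B1OC(C)(C)C(C)(C)O1 (Bpin of 21); hydrogen peroxide, OO (O of 22)
Why: Sterically governed iridium-catalysed C–H borylation can reach only the one C–H without an ortho neighbour (ring E, para to the diaryl ether oxygen), and oxidation of the C–B bond puts the hydroxyl at that same carbon.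

Step 10
Reactants: 23 methyl methoxyacetate; 24 methyl formate
Product: 26 methyl (Z)-3-chloro-2-methoxyacrylate, via sodium enolate 25 (not isolated)
Conditions: NaH, THF, 0 °C → rt; volatiles removed; (COCl)2, DMF (cat.), CH2Cl2, 0 °C → rt; distillation
Reagents that add atoms: sodium hydride, [Na+].[H-] (Na of 25); oxalyl chloride, O=C(Cl)C(=O)Cl (Cl of 26)
Why: Crossed Claisen formylation of the only enolisable ester gives the stabilised enolate, and oxalyl chloride/DMF converts such 1,3-dicarbonyl enolates into β-chlorovinyl carbonyl compounds with the chloride expected trans to the ester.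

Step 11
Reactants: 22 E–F phenol; 26 methyl (Z)-3-chloro-2-methoxyacrylate
Product: 27 methyl (Z)-3-[3,5-dimethoxy-4-(3,4,5-trimethoxyphenoxy)phenoxy]-2-methoxyacrylate
Conditions: K2CO3, DABCO (10 mol %), DMF, 50 °C
Reagents that add atoms: none
Why: Nucleophilic vinylic substitution (addition–elimination) of a β-chloroacrylate by an unhindered phenoxide is accelerated by DABCO, and reversible re-addition should steer the product to the more stable Z isomer with the aryloxy group trans to the ester.

Step 12
Reactants: 27 methyl (Z)-aryloxyacrylate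
Product: 28 (Z)-3-[3,5-dimethoxy-4-(3,4,5-trimethoxyphenoxy)phenoxy]-2-methoxyacrylic acid
Conditions: LiOH, THF–H2O, rt; 1 M HCl to pH 3, 0 °C
Reagents that add atoms: lithium hydroxide, [Li+].[OH-] (carboxyl O)
Why: In this saponification hydroxide attacks the ester carbonyl faster than the donor-deactivated β-carbon, as in the usual hydrolysis of 3-aryloxyacrylates, and the alkene geometry is not touched.

Step 13
Reactants: 28 (Z)-aryloxyacrylic acid
Product: 30 (Z)-1-diazo-3-methoxy-4-[3,5-dimethoxy-4-(3,4,5-trimethoxyphenoxy)phenoxy]but-3-en-2-one, via acid chloride 29 (not isolated)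
Conditions: 1-chloro-N,N,2-trimethylprop-1-en-1-amine, CH2Cl2, 0 °C; then CH2N2 (excess), Et2O, 0 °C
Reagents that add atoms: 1-chloro-N,N,2-trimethylprop-1-en-1-amine, CC(C)=C(Cl)N(C)C (Cl of 29); diazomethane, C=[N+]=[N-] (CHN2 of 30)
Why: This is the acylation of diazomethane (first stage of the Arndt–Eistert sequence), with the acid chloride made under neutral conditions so that no HCl meets the enol ether, and the trisubstituted, doubly oxygenated alkene is too electron-rich to act as a dipolarophile toward diazomethane.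

Step 14
Reactants: 17 A–B–C ethynyl ether; 30 (Z)-diazoketone
Product: 35 hexamer tetradecamethyl ether with free C-3 hydroxyl on ring D, via vinylketene 31 (not isolated), via vinylcyclobutenone 32 (not isolated), via dienylketene 33 (not isolated), via cyclohexadienone 34 (not isolated)
Conditions: 365 nm LED, dry degassed toluene, 20 °C, 30 added slowly to 17 (1.2 equiv); then dark, 100 °C
Reagents that add atoms: none
Why: Proposed new method: the closest known reaction type is the Danheiser benzannulation of photochemically generated vinylketenes with alkoxy- and siloxyalkynes, extended here to an aryloxyalkyne and to a vinylketene carrying two oxygen substituents. Light at 365 nm, where only the diazoketone and not the polymethoxy diaryl ethers absorbs, expels N2 and drives a Wolff 1,2-shift of the dioxyvinyl group (bond C-5–C-6) with retention of its Z geometry to give 31, whose in-plane C=O π* LUMO is orthogonal to the donor-loaded vinyl π system and so should stay electrophilic. The polarised alkyne of 17 attacks the ketene carbonyl carbon with its CH terminus, which fixes the regiochemistry of the [2+2] step (bonds C-2–C-3 and C-6–C-1) and with it the 1,3 relation of the C-1 ether and the C-3 hydroxyl. At 100 °C 32 opens in a reversible conrotatory 4π process, only the isomer 33 whose vinyl arm has rotated inward can react further, and ring D closes by disrotatory 6π electrocyclisation (bond C-3–C-4) followed by tautomerisation of dienone 34 to the phenol. The Z alkene places H rather than the E–F aryloxy group on the inside of the closing triene, and no stereocentre survives in 35. Running light and heat as separate stages keeps the product phenol away from free ketene, and the aryl ynol ether has no β-hydrogen for retro-ene loss during heating.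

Step 15
Reactants: 35 hexamer tetradecamethyl ether
Product: 36 target CNP0270681.0
Conditions: BBr3 (40 equiv), CH2Cl2, −78 °C → rt, Ar; MeOH, 0 °C; evaporation; Sephadex LH-20, degassed solvents
Reagents that add atoms: none
Why: Lewis-acid ether cleavage with BBr3 removes methyl by bromide attack on the O-methyl carbon and cannot break aryl–O–aryl bonds, so all fourteen methyl ethers should fall while the five diaryl ethers stay.

Compound list
1 | 2,4,6-trimethoxyphenol | COc1cc(OC)c(O)c(OC)c1 | starting material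
2 | 4-fluoro-2,6-dimethoxybenzaldehyde | COc1cc(F)cc(OC)c1C=O | starting material
3 | 2,6-dimethoxy-4-(2,4,6-trimethoxyphenoxy)benzaldehyde | COc1cc(OC)c(Oc2cc(OC)c(C=O)c(OC)c2)c(OC)c1 | intermediate
4 | 2,6-dimethoxy-4-(2,4,6-trimethoxyphenoxy)phenyl formate | COc1cc(OC)c(Oc2cc(OC)c(OC=O)c(OC)c2)c(OC)c1 | intermediate
5 | 2,6-dimethoxy-4-(2,4,6-trimethoxyphenoxy)phenol (A–B phenol) | COc1cc(OC)c(Oc2cc(OC)c(O)c(OC)c2)c(OC)c1 | intermediate
6 | 5-fluoro-1,2,3-trimethoxybenzene | COc1cc(F)cc(OC)c1OC | starting material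
7 | (6-fluoro-2,3,4-trimethoxyphenyl)lithium | COc1cc(F)c([Li])c(OC)c1OC | intermediate
8 | 6-fluoro-2,3,4-trimethoxybenzaldehyde | COc1cc(F)c(C=O)c(OC)c1OC | intermediate
9 | A–B–C aldehyde (formyl on C-6 of ring C) | COc1cc(OC)c(Oc2cc(OC)c(Oc3cc(OC)c(OC)c(OC)c3C=O)c(OC)c2)c(OC)c1 | intermediate
10 | A–B–C formate | COc1cc(OC)c(Oc2cc(OC)c(Oc3cc(OC)c(OC)c(OC)c3OC=O)c(OC)c2)c(OC)c1 | intermediate
11 | A–B–C phenol (hydroxyl on C-6 of ring C) | COc1cc(OC)c(Oc2cc(OC)c(Oc3cc(OC)c(OC)c(OC)c3O)c(OC)c2)c(OC)c1 | intermediate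
12 | trichloroethylene | ClC=C(Cl)Cl | starting material
13 | dichloroacetylene | ClC#CCl | intermediate
14 | A–B–C (E)-1,2-dichlorovinyl ether | COc1cc(OC)c(Oc2cc(OC)c(Oc3cc(OC)c(OC)c(OC)c3O/C(Cl)=C\Cl)c(OC)c2)c(OC)c1 | intermediate
15 | A–B–C chloroethynyl ether | COc1cc(OC)c(Oc2cc(OC)c(Oc3cc(OC)c(OC)c(OC)c3OC#CCl)c(OC)c2)c(OC)c1 | intermediate
16 | lithium A–B–C-oxyacetylide | COc1cc(OC)c(Oc2cc(OC)c(Oc3cc(OC)c(OC)c(OC)c3OC#C[Li])c(OC)c2)c(OC)c1 | intermediate
17 | A–B–C ethynyl ether | COc1cc(OC)c(Oc2cc(OC)c(Oc3cc(OC)c(OC)c(OC)c3OC#C)c(OC)c2)c(OC)c1 | intermediate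
18 | 2,6-dimethoxyphenol | COc1cccc(OC)c1O | starting material
19 | 5-iodo-1,2,3-trimethoxybenzene | COc1cc(I)cc(OC)c1OC | starting material
20 | 5-(2,6-dimethoxyphenoxy)-1,2,3-trimethoxybenzene | COc1cccc(OC)c1Oc1cc(OC)c(OC)c(OC)c1 | intermediate
21 | 2-[3,5-dimethoxy-4-(3,4,5-trimethoxyphenoxy)phenyl]-4,4,5,5-tetramethyl-1,3,2-dioxaborolane | COc1cc(B2OC(C)(C)C(C)(C)O2)cc(OC)c1Oc1cc(OC)c(OC)c(OC)c1 | intermediate
22 | 3,5-dimethoxy-4-(3,4,5-trimethoxyphenoxy)phenol (E–F phenol) | COc1cc(O)cc(OC)c1Oc1cc(OC)c(OC)c(OC)c1 | intermediate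
23 | methyl methoxyacetate | COCC(=O)OC | starting material
24 | methyl formate | COC=O | starting material
25 | sodium (Z)-2,3-dimethoxy-3-oxoprop-1-en-1-olate | COC(=O)/C(OC)=C/[O-].[Na+] | intermediate
26 | methyl (Z)-3-chloro-2-methoxyacrylate | COC(=O)/C(OC)=C/Cl | intermediate
27 | methyl (Z)-3-(E–F-oxy)-2-methoxyacrylate | COC(=O)/C(OC)=C/Oc1cc(OC)c(Oc2cc(OC)c(OC)c(OC)c2)c(OC)c1 | intermediate
28 | (Z)-3-(E–F-oxy)-2-methoxyacrylic acid | OC(=O)/C(OC)=C/Oc1cc(OC)c(Oc2cc(OC)c(OC)c(OC)c2)c(OC)c1 | intermediate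
29 | (Z)-3-(E–F-oxy)-2-methoxyacryloyl chloride | ClC(=O)/C(OC)=C/Oc1cc(OC)c(Oc2cc(OC)c(OC)c(OC)c2)c(OC)c1 | intermediate
30 | (Z)-1-diazo-3-methoxy-4-(E–F-oxy)but-3-en-2-one | [N-]=[N+]=CC(=O)/C(OC)=C/Oc1cc(OC)c(Oc2cc(OC)c(OC)c(OC)c2)c(OC)c1 | intermediate
31 | (3Z)-3-methoxy-4-(E–F-oxy)buta-1,3-dien-1-one (vinylketene) | O=C=C/C(OC)=C/Oc1cc(OC)c(Oc2cc(OC)c(OC)c(OC)c2)c(OC)c1 | intermediate
32 | 3-(A–B–C-oxy)-4-[(Z)-1-methoxy-2-(E–F-oxy)vinyl]cyclobut-2-en-1-one (racemic, transient) | O=C1C=C(Oc2c(Oc3c(OC)cc(Oc4c(OC)cc(OC)cc4OC)cc3OC)cc(OC)c(OC)c2OC)C1/C(OC)=C/Oc1cc(OC)c(Oc2cc(OC)c(OC)c(OC)c2)c(OC)c1 | intermediate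
33 | (3E,5Z)-3-(A–B–C-oxy)-5-methoxy-6-(E–F-oxy)hexa-1,3,5-trien-1-one (ketene and dioxyvinyl arms cis on the central alkene) | O=C=C/C(Oc1c(Oc2c(OC)cc(Oc3c(OC)cc(OC)cc3OC)cc2OC)cc(OC)c(OC)c1OC)=C\C(OC)=C\Oc1cc(OC)c(Oc2cc(OC)c(OC)c(OC)c2)c(OC)c1 | intermediate
34 | 3-(A–B–C-oxy)-5-methoxy-6-(E–F-oxy)cyclohexa-2,4-dien-1-one (racemic, transient) | O=C1C=C(Oc2c(Oc3c(OC)cc(Oc4c(OC)cc(OC)cc4OC)cc3OC)cc(OC)c(OC)c2OC)C=C(OC)C1Oc1cc(OC)c(Oc2cc(OC)c(OC)c(OC)c2)c(OC)c1 | intermediate
35 | hexamer tetradecamethyl ether, free C-3 hydroxyl on ring D | COc1cc(OC)c(Oc2cc(OC)c(Oc3cc(OC)c(OC)c(OC)c3Oc3cc(O)c(Oc4cc(OC)c(Oc5cc(OC)c(OC)c(OC)c5)c(OC)c4)c(OC)c3)c(OC)c2)c(OC)c1 | intermediate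
36 | CNP0270681.0 (achiral) | Oc1cc(O)c(Oc2cc(O)c(Oc3cc(O)c(O)c(O)c3Oc3cc(O)c(Oc4cc(O)c(Oc5cc(O)c(O)c(O)c5)c(O)c4)c(O)c3)c(O)c2)c(O)c1 | target

Total step count: 15. Longest linear sequence: 8 (steps 1, 2, 4, 5, 6, 7, 14, 15).

Steps most likely to fail

1. Step 14. Capture of the vinylketene by the less donating aryloxyalkyne may be too slow, so that the ketene dimerises or is lost to traces of nucleophile. The terminal ynol ether may polymerise. Light may also isomerise the enol ether and turn the aryloxy group to the inside of the triene, which would stall the 6π closure. The fallback uses known chemistry only, sets out from phenol 11 and rejoins the route at target 36. Phenol 11 is coupled with fluoroaldehyde 2 under the conditions of step 1 to the A–B–C–D aldehyde F1. Baeyer–Villiger oxidation gives the tetramer formate F2, and methanolysis gives the tetramer phenol F3. Its crowded hydroxyl is then arylated with pinacol boronate 21 (isolated after the first half of step 9) in a Chan–Lam coupling (Cu(OAc)2, pyridine, B(OH)3, 4 Å sieves, O2) to the hexamer pentadecamethyl ether F4. The conditions of step 15 convert this into 36.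

2. Step 4. Substitution may be sluggish because a crowded phenoxide meets a donor-loaded fluoroarene, and the phenoxide may decay oxidatively at the temperature needed. The fallback sets out from phenol 5 and returns at aldehyde 9. Commercial 5-bromo-1,2,3-trimethoxybenzene is formylated (Rieche, Cl2CHOMe/SnCl4) to 6-bromo-2,3,4-trimethoxybenzaldehyde F5. This is joined to 5 by copper catalysis (Ullmann, CuI/picolinic acid/K3PO4/DMSO), where the ortho formyl group assists the metal insertion and no Meisenheimer adduct has to be stabilised.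

3. Step 15. Ether cleavage may stop short at some of the fourteen sites, and the pyrogallol-type rings may oxidise in air during direct isolation. The fallback sets out from 35 and returns at 36, replacing direct isolation by a derivatise–purify–release sequence. The crude product of the BBr3 reaction is acetylated at once (Ac2O, pyridine) to the hexamer pentadecaacetate F6. This is air-stable and can be chromatographed free of under-cleaved material. It is then deacetylated under Zemplén conditions (NaOMe cat., degassed MeOH, acidic resin) to 36.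

Further compounds
F1 | step 14 | A–B–C–D aldehyde (formyl on C-4 of ring D) | COc1cc(OC)c(Oc2cc(OC)c(Oc3cc(OC)c(OC)c(OC)c3Oc3cc(OC)c(C=O)c(OC)c3)c(OC)c2)c(OC)c1
F2 | step 14 | tetramer formate | COc1cc(OC)c(Oc2cc(OC)c(Oc3cc(OC)c(OC)c(OC)c3Oc3cc(OC)c(OC=O)c(OC)c3)c(OC)c2)c(OC)c1
F3 | step 14 | tetramer phenol (hydroxyl on C-4 of ring D) | COc1cc(OC)c(Oc2cc(OC)c(Oc3cc(OC)c(OC)c(OC)c3Oc3cc(OC)c(O)c(OC)c3)c(OC)c2)c(OC)c1
F4 | step 14 | hexamer pentadecamethyl ether | COc1cc(OC)c(Oc2cc(OC)c(Oc3cc(OC)c(OC)c(OC)c3Oc3cc(OC)c(Oc4cc(OC)c(Oc5cc(OC)c(OC)c(OC)c5)c(OC)c4)c(OC)c3)c(OC)c2)c(OC)c1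
F5 | step 4 | 6-bromo-2,3,4-trimethoxybenzaldehyde | COc1cc(Br)c(C=O)c(OC)c1OC
F6 | step 15 | hexamer pentadecaacetate | CC(=O)Oc1cc(OC(C)=O)c(Oc2cc(OC(C)=O)c(Oc3cc(OC(C)=O)c(OC(C)=O)c(OC(C)=O)c3Oc3cc(OC(C)=O)c(Oc4cc(OC(C)=O)c(Oc5cc(OC(C)=O)c(OC(C)=O)c(OC(C)=O)c5)c(OC(C)=O)c4)c(OC(C)=O)c3)c(OC(C)=O)c2)c(OC(C)=O)c1
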